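**Strategy.** The left trans-decalin is cut at C5–C6 and C9–C10, leaving ring A as 2,4,4-trimethylcyclohex-2-enone. Its C5=C10 enone double bond takes up three components in one flask: a C6–C8 Grignard reagent adds to C5 under copper–ligand control, and the resulting enolate is allylated at C10 (C9, C11, C12). Because the electrophile enters anti to the new C5 chain, C6 and C9 end trans, which fixes the trans fusion and the quaternary C10. The cis-fused right decalin arises from the same logic with methyl introduced last. A carbonyl-ene reaction then closes ring B, and a B-alkyl Suzuki coupling joins the halves.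

Key step: step 1

Remark (numbering): left decalin C1–C10 (ring A = C1–C5, C10; ring B = C5–C10), C26 = exocyclic methylene carbon, C11–C12 = bridge; the right decalin is primed, with C9′ bonded to C12.
Remark (stereochemistry): the SMILES defines a trans-fused left decalin (5S,9S,10S) and a cis-fused right decalin (5′R,10′S; H-5′ and CH3-10′ on the same face); the route is built for exactly this.
Assumption: (R,S)-Josiphos [(R)-1-{(S)-2-(diphenylphosphino)ferrocenyl}ethyldicyclohexylphosphine] is taken to deliver the alkyl group to the enone face that gives 3S in 5; if the sense proves the reverse, the two ligand enantiomers are exchanged between steps 1 and 8.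

Step 1
Reactants: 1 2,4,4-trimethylcyclohex-2-en-1-one; 2 [2-(1,3-dioxan-2-yl)ethyl]magnesium bromide; 3 allyl bromide
Product: 5 (2R,3S)-2-allyl-3-[2-(1,3-dioxan-2-yl)ethyl]-2,4,4-trimethylcyclohexan-1-one, via magnesium enolate 4 (not isolated)
Conditions: CuBr·SMe2 (5 mol %), (R,S)-Josiphos (6 mol %), 2 (1.3 equiv), t-BuOMe/2-MeTHF, −78 °C; then 3 (3 equiv), DMPU, −78 to 0 °C
Reagents that add atoms: [2-(1,3-dioxan-2-yl)ethyl]magnesium bromide (2), Br[Mg]CCC1OCCCO1; allyl bromide (3), C=CCBr
Why: The chiral copper–Josiphos alkyl species adds the C6–C8 chain of 2 to C5 of enone 1, and the magnesium enolate 4 so formed is C-allylated at C10 by 3 in the same flask, so that C5–C6 and C9–C10 are made in one operation. The closest known reaction type is the copper-catalysed asymmetric conjugate addition of Grignard reagents to cyclic enones with electrophilic trapping of the magnesium enolate (three-component vicinal dialkylation). No ring is closed here; ring B is completed in step 5 from the two new substituents. C5 is set by the ligand (face selection at the enone β-carbon), and C10 by the substrate, because the allyl halide approaches the enolate face anti to the C5 side chain; C6 and C9 therefore end trans, which is the trans ring fusion with the angular methyl cis to C6. The step needs β-attack on a hindered α-methyl, γ,γ-dimethyl enone (helped by the unhindered primary Grignard reagent and copper activation) and C- rather than O-allylation of a tetrasubstituted enolate (helped by the soft allylic bromide and DMPU).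

Step 2
Reactants: 5 (2R,3S)-2-allyl-3-[2-(1,3-dioxan-2-yl)ethyl]-2,4,4-trimethylcyclohexan-1-one
Product: 6 2-{2-[(1S,2R)-2-allyl-2,6,6-trimethylcyclohexyl]ethyl}-1,3-dioxane
Conditions: N2H4·H2O, KOH, diethylene glycol, 130 °C then 200 °C, argon
Reagents that add atoms: none
Why: Wolff–Kishner reduction (Huang–Minlon procedure) removes the ring-A carbonyl (C1) through its hydrazone; the acetal and the isolated alkene are base-stable and neither stereocentre is enolisable.

Step 3
Reactants: 6 2-{2-[(1S,2R)-2-allyl-2,6,6-trimethylcyclohexyl]ethyl}-1,3-dioxane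
Product: 7 2-{2-[(1S,2R)-2,6,6-trimethyl-2-[(E)-prop-1-en-1-yl]cyclohexyl]ethyl}-1,3-dioxane
Conditions: RuHCl(CO)(PPh3)3 (2 mol %), toluene, 80 °C
Reagents that add atoms: none
Why: Ruthenium hydride-catalysed alkene isomerisation (hydrometalation/β-hydride elimination) should move the terminal double bond one position to the (E)-propenyl isomer, and it cannot travel further because C10 is quaternary.

Step 4
Reactants: 7 2-{2-[(1S,2R)-2,6,6-trimethyl-2-[(E)-prop-1-en-1-yl]cyclohexyl]ethyl}-1,3-dioxane
Product: 8 3-{(1S,2R)-2,6,6-trimethyl-2-[(E)-prop-1-en-1-yl]cyclohexyl}propanal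
Conditions: 2 M HCl, THF, 45 °C
Reagents that add atoms: water, O
Why: Acid-catalysed acetal hydrolysis frees the C8 aldehyde; the disubstituted alkene should be inert to dilute aqueous acid at this temperature.

Step 5
Reactants: 8 3-{(1S,2R)-2,6,6-trimethyl-2-[(E)-prop-1-en-1-yl]cyclohexyl}propanal
Product: 9 (1R,2R,4aS,8aS)-5,5,8a-trimethyl-1-vinyldecahydronaphthalen-2-ol
Conditions: Me2AlCl (1.5 equiv), CH2Cl2, −78 to 0 °C
Reagents that add atoms: none
Why: Lewis acid-promoted intramolecular carbonyl-ene reaction (the citronellal-to-isopulegol type): propenyl carbon C9 bonds to the complexed aldehyde carbon C8 in a six-membered closure through a chair transition state while a methyl hydrogen passes to oxygen, which closes ring B with hydroxyl and vinyl trans-diequatorial (C9–H α as in the target) on the trans ring fusion set in step 1; the C8 carbinol configuration is immaterial because it is oxidised in step 14.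

Step 6
Reactants: 10 4,4-dimethylcyclohex-2-en-1-one
Product: 11 2-iodo-4,4-dimethylcyclohex-2-en-1-one
Conditions: iodine, pyridine, CH2Cl2, 0 °C to rt
Reagents that add atoms: iodine, [I][I]
Why: α-Iodination of a cyclic enone by an addition–elimination sequence (conjugate addition of pyridine, iodination of the enolate, loss of pyridine).

Step 7
Reactants: 11 2-iodo-4,4-dimethylcyclohex-2-en-1-one; 12 tributyl(vinyl)stannane
Product: 13 4,4-dimethyl-2-vinylcyclohex-2-en-1-one
Conditions: Pd2(dba)3 (2.5 mol %), AsPh3 (10 mol %), CuI (10 mol %), NMP, rt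
Reagents that add atoms: tributyl(vinyl)stannane (12), C=C[Sn](CCCC)(CCCC)CCCC
Why: Stille coupling of the α-iodoenone with the vinylstannane installs the future C9′ carbon on C10′ before the methyl group.

Step 8
Reactants: 13 4,4-dimethyl-2-vinylcyclohex-2-en-1-one; 14 4-bromo-2-methylbut-1-ene; 15 iodomethane
Product: 18 (2R,3R)-2,4,4-trimethyl-3-(3-methylbut-3-en-1-yl)-2-vinylcyclohexan-1-one, via Grignard reagent 16 (not isolated), via magnesium dienolate 17 (not isolated)
Conditions: 14, Mg, Et2O, rt; then 13, CuBr·SMe2 (5 mol %), (S,R)-Josiphos (6 mol %), t-BuOMe, −78 °C; then 15 (5 equiv), DMPU, −78 to 0 °C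
Reagents that add atoms: 4-bromo-2-methylbut-1-ene (14), C=C(C)CCBr; iodomethane (15), CI
Why: The same copper-catalysed conjugate addition/enolate alkylation as in step 1, with the mirror-image ligand setting C5′ and iodomethane attacking dienolate 17 at C10′ anti to the new C5′ chain, so the vinyl group ends cis to that chain, which is the arrangement required for the cis ring fusion.

Step 9
Reactants: 18 (2R,3R)-2,4,4-trimethyl-3-(3-methylbut-3-en-1-yl)-2-vinylcyclohexan-1-one
Product: 19 (1R,2R)-1,3,3-trimethyl-2-(3-methylbut-3-en-1-yl)-1-vinylcyclohexane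
Conditions: N2H4·H2O, KOH, diethylene glycol, 130 °C then 200 °C, argon
Reagents that add atoms: none
Why: Wolff–Kishner reduction removes the C1′ carbonyl; the vinyl group on the quaternary carbon cannot conjugate or migrate and both alkenes are base-stable.

Step 10
Reactants: 19 (1R,2R)-1,3,3-trimethyl-2-(3-methylbut-3-en-1-yl)-1-vinylcyclohexane
Product: 20 (4aR,8aR)-2,5,5,8a-tetramethyl-3,4,4a,5,6,7,8,8a-octahydronaphthalene
Conditions: second-generation Grubbs catalyst (H2IMes)(PCy3)Cl2Ru=CHPh (5 mol %), CH2Cl2, 40 °C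
Reagents that add atoms: none
Why: Ring-closing olefin metathesis between the vinyl group and the 1,1-disubstituted alkene, which are held cis on ring A′, should close ring B′ as a cis-fused trisubstituted cyclohexene (C8′=C9′) with loss of ethene.

Step 11
Reactants: 20 (4aR,8aR)-2,5,5,8a-tetramethyl-3,4,4a,5,6,7,8,8a-octahydronaphthalene
Product: 22 (4aR,8aS)-2,5,5,8a-tetramethyloctahydronaphthalen-1(2H)-one, via alkylborane 21 (not isolated)
Conditions: BH3·THF, THF, 0 °C to rt; then N-methylmorpholine N-oxide, (n-Pr4N)RuO4 (5 mol %), 4 Å MS, CH2Cl2, rt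
Reagents that add atoms: N-methylmorpholine N-oxide, C[N+]1([O-])CCOCC1
Why: Anti-Markovnikov hydroboration places boron on the less substituted alkene carbon C9′ (21 is drawn as the monoalkylborane), and amine-oxide/perruthenate oxidation converts the C–B bond through the alcohol into the ketone in the same flask; the C8′ methyl centre forms as an epimer mixture that is erased in step 12.

Step 12
Reactants: 22 (4aR,8aS)-2,5,5,8a-tetramethyloctahydronaphthalen-1(2H)-one
Product: 23 (4aR,8aS)-2,5,5,8a-tetramethyl-3,4,4a,5,6,7,8,8a-octahydronaphthalen-1-yl trifluoromethanesulfonate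
Conditions: KN(SiMe3)2, THF, −78 to 0 °C; then PhNTf2, −78 °C to rt
Reagents that add atoms: N-phenylbis(trifluoromethanesulfonimide), O=S(=O)(N(c1ccccc1)S(=O)(=O)C(F)(F)F)C(F)(F)F
Why: Enolisation can occur only toward C8′ because C10′ is quaternary, so O-sulfonylation of the potassium enolate should give the tetrasubstituted enol triflate regiospecifically.

Step 13
Reactants: 9 (1R,2R,4aS,8aS)-5,5,8a-trimethyl-1-vinyldecahydronaphthalen-2-ol; 23 (4aR,8aS)-2,5,5,8a-tetramethyl-3,4,4a,5,6,7,8,8a-octahydronaphthalen-1-yl trifluoromethanesulfonate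
Product: 25 (1R,2R,4aS,8aS)-5,5,8a-trimethyl-1-{2-[(4aR,8aS)-2,5,5,8a-tetramethyl-3,4,4a,5,6,7,8,8a-octahydronaphthalen-1-yl]ethyl}decahydronaphthalen-2-ol, via alkylborane 24 (not isolated)
Conditions: 9, 9-BBN (2.5 equiv), THF, 0 °C to rt; then 23, PdCl2(dppf) (5 mol %), AsPh3 (10 mol %), Cs2CO3 (3 equiv), DMF/H2O, 50 °C
Reagents that add atoms: triflate 23, O=S(=O)(OC1=C(C)CC[C@@H]2C(C)(C)CCC[C@]12C)C(F)(F)F
Why: Anti-Markovnikov hydroboration of the vinyl group followed by B-alkyl Suzuki–Miyaura coupling of the primary alkylborane with the alkenyl triflate should form the C12–C9′ bond and fix the tetrasubstituted C8′=C9′ double bond regiospecifically; the free hydroxyl is carried as its borinate (24).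

Step 14
Reactants: 25 (1R,2R,4aS,8aS)-5,5,8a-trimethyl-1-{2-[(4aR,8aS)-2,5,5,8a-tetramethyl-3,4,4a,5,6,7,8,8a-octahydronaphthalen-1-yl]ethyl}decahydronaphthalen-2-ol
Product: 26 (1R,4aS,8aS)-5,5,8a-trimethyl-1-{2-[(4aR,8aS)-2,5,5,8a-tetramethyl-3,4,4a,5,6,7,8,8a-octahydronaphthalen-1-yl]ethyl}octahydronaphthalen-2(1H)-one
Conditions: Dess–Martin periodinane, CH2Cl2, rt
Reagents that add atoms: none
Why: Dess–Martin oxidation of the secondary alcohol gives the C8 ketone; C9 is now α to the carbonyl and its equatorial side chain is the thermodynamically preferred epimer.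

Step 15
Reactants: 26 (1R,4aS,8aS)-5,5,8a-trimethyl-1-{2-[(4aR,8aS)-2,5,5,8a-tetramethyl-3,4,4a,5,6,7,8,8a-octahydronaphthalen-1-yl]ethyl}octahydronaphthalen-2(1H)-one; 27 methyltriphenylphosphonium bromide
Product: 29 (1S,4aS,8aS)-5,5,8a-trimethyl-2-methylidene-1-{2-[(4aR,8aS)-2,5,5,8a-tetramethyl-3,4,4a,5,6,7,8,8a-octahydronaphthalen-1-yl]ethyl}decahydronaphthalene, via phosphorus ylide 28 (not isolated)
Conditions: 27, KOtBu, toluene, 0 to 80 °C
Reagents that add atoms: methyltriphenylphosphonium bromide (27), C[P+](c1ccccc1)(c1ccccc1)c1ccccc1.[Br-]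
Why: Wittig methylenation of the hindered C8 ketone with the non-stabilised ylide installs C26; the tetrasubstituted alkene is inert and any C9 epimerisation under the basic conditions converges on the equatorial epimer of the target.

Compound list
1 | 2,4,4-trimethylcyclohex-2-en-1-one | CC1=CC(C)(C)CCC1=O | starting material
2 | [2-(1,3-dioxan-2-yl)ethyl]magnesium bromide | Br[Mg]CCC1OCCCO1 | starting material
3 | allyl bromide | C=CCBr | starting material
4 | bromomagnesium enolate of the conjugate adduct (3S) | Br[Mg]OC1=C(C)[C@@H](CCC2OCCCO2)C(C)(C)CC1 | intermediate (not isolated)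
5 | (2R,3S)-2-allyl-3-[2-(1,3-dioxan-2-yl)ethyl]-2,4,4-trimethylcyclohexan-1-one (allyl trans to the C3 chain) | O=C1CCC(C)(C)[C@H](CCC2OCCCO2)[C@@]1(C)CC=C | intermediate
6 | 2-{2-[(1S,2R)-2-allyl-2,6,6-trimethylcyclohexyl]ethyl}-1,3-dioxane | C1CCC(C)(C)[C@H](CCC2OCCCO2)[C@@]1(C)CC=C | intermediate
7 | 2-{2-[(1S,2R)-2,6,6-trimethyl-2-[(E)-prop-1-en-1-yl]cyclohexyl]ethyl}-1,3-dioxane | C1CCC(C)(C)[C@H](CCC2OCCCO2)[C@@]1(C)/C=C/C | intermediate
8 | 3-{(1S,2R)-2,6,6-trimethyl-2-[(E)-prop-1-en-1-yl]cyclohexyl}propanal | C1CCC(C)(C)[C@H](CCC=O)[C@@]1(C)/C=C/C | intermediate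
9 | (1R,2R,4aS,8aS)-5,5,8a-trimethyl-1-vinyldecahydronaphthalen-2-ol (trans-fused) | O[C@@H]1CC[C@H]2C(C)(C)CCC[C@]2(C)[C@H]1C=C | intermediate
10 | 4,4-dimethylcyclohex-2-en-1-one | CC1(C)C=CC(=O)CC1 | starting material
11 | 2-iodo-4,4-dimethylcyclohex-2-en-1-one | CC1(C)C=C(I)C(=O)CC1 | intermediate
12 | tributyl(vinyl)stannane | C=C[Sn](CCCC)(CCCC)CCCC | starting material
13 | 4,4-dimethyl-2-vinylcyclohex-2-en-1-one | C=CC1=CC(C)(C)CCC1=O | intermediate
14 | 4-bromo-2-methylbut-1-ene | C=C(C)CCBr | starting material
15 | iodomethane | CI | starting material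
16 | (3-methylbut-3-en-1-yl)magnesium bromide | C=C(C)CC[Mg]Br | intermediate (not isolated)
17 | bromomagnesium dienolate of the conjugate adduct (3R) | Br[Mg]OC1=C(C=C)[C@H](CCC(C)=C)C(C)(C)CC1 | intermediate (not isolated)
18 | (2R,3R)-2,4,4-trimethyl-3-(3-methylbut-3-en-1-yl)-2-vinylcyclohexan-1-one (vinyl cis to the C3 chain) | O=C1CCC(C)(C)[C@@H](CCC(C)=C)[C@@]1(C)C=C | intermediate
19 | (1R,2R)-1,3,3-trimethyl-2-(3-methylbut-3-en-1-yl)-1-vinylcyclohexane | C1CCC(C)(C)[C@@H](CCC(C)=C)[C@@]1(C)C=C | intermediate
20 | (4aR,8aR)-2,5,5,8a-tetramethyl-3,4,4a,5,6,7,8,8a-octahydronaphthalene (cis-fused) | C1=C(C)CC[C@@H]2C(C)(C)CCC[C@]12C | intermediate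
21 | alkylborane from 20 (boron on C1 of the octahydronaphthalene; C1 and C2 epimers) | BC1C(C)CC[C@@H]2C(C)(C)CCC[C@]12C | intermediate (not isolated)
22 | (4aR,8aS)-2,5,5,8a-tetramethyloctahydronaphthalen-1(2H)-one (cis-fused; C2 epimers) | O=C1C(C)CC[C@@H]2C(C)(C)CCC[C@]12C | intermediate
23 | (4aR,8aS)-2,5,5,8a-tetramethyl-3,4,4a,5,6,7,8,8a-octahydronaphthalen-1-yl trifluoromethanesulfonate | O=S(=O)(OC1=C(C)CC[C@@H]2C(C)(C)CCC[C@]12C)C(F)(F)F | intermediate
24 | B-alkyl-9-BBN from 9 with the hydroxyl as its 9-BBN borinate | B1(O[C@@H]3CC[C@H]4C(C)(C)CCC[C@]4(C)[C@H]3CCB5C6CCCC5CCC6)C2CCCC1CCC2 | intermediate (not isolated)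
25 | (1R,2R,4aS,8aS)-5,5,8a-trimethyl-1-{2-[(4aR,8aS)-2,5,5,8a-tetramethyl-3,4,4a,5,6,7,8,8a-octahydronaphthalen-1-yl]ethyl}decahydronaphthalen-2-ol | O[C@@H]1CC[C@H]2C(C)(C)CCC[C@]2(C)[C@H]1CCC1=C(C)CC[C@@H]2C(C)(C)CCC[C@]12C | intermediate
26 | (1R,4aS,8aS)-5,5,8a-trimethyl-1-{2-[(4aR,8aS)-2,5,5,8a-tetramethyl-3,4,4a,5,6,7,8,8a-octahydronaphthalen-1-yl]ethyl}octahydronaphthalen-2(1H)-one | O=C1CC[C@H]2C(C)(C)CCC[C@]2(C)[C@H]1CCC1=C(C)CC[C@@H]2C(C)(C)CCC[C@]12C | intermediate
27 | methyltriphenylphosphonium bromide | C[P+](c1ccccc1)(c1ccccc1)c1ccccc1.[Br-] | starting material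
28 | methylidenetriphenylphosphorane | C=P(c1ccccc1)(c1ccccc1)c1ccccc1 | intermediate (not isolated)
29 | (1S,4aS,8aS)-5,5,8a-trimethyl-2-methylidene-1-{2-[(4aR,8aS)-2,5,5,8a-tetramethyl-3,4,4a,5,6,7,8,8a-octahydronaphthalen-1-yl]ethyl}decahydronaphthalene | C=C1CC[C@H]2C(C)(C)CCC[C@]2(C)[C@H]1CCC1=C(C)CC[C@@H]2C(C)(C)CCC[C@]12C | target

Total step count: 15 (left half steps 1–5, right half steps 6–12, union and finish steps 13–15).
Longest linear sequence: 10 steps (10 to 29 through steps 6–15).

Steps most likely to fail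

Step 1. Risk: slow conjugate addition to the α-methylated, γ-quaternary enone and sluggish C-allylation of the tetrasubstituted magnesium enolate, with competing 1,2-addition, proton quench or O-allylation eroding yield and selectivity. The fallback sets out from 1 and returns at 5 and makes the two bonds in two operations. Copper-catalysed conjugate addition of the diorganozinc reagent derived from 2-(2-bromoethyl)-1,3-dioxane (Cu(OTf)2 with a phosphoramidite ligand, as used for 4,4-dimethylcyclohexenone) is followed by capture of the zinc enolate with allyl chloroformate, giving the allyl enol carbonate F1. Pd(PPh3)4 then triggers decarboxylative allylation, the allyl group again entering anti to the C3 chain, to give 5.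

Step 8. Risk: polymerisation or Diels–Alder dimerisation of the cross-conjugated vinyl enone 13, and alkylation of dienolate 17 at the vinyl terminus instead of C2. The fallback sets out from 10 and returns at 18. The same copper-catalysed conjugate addition of 16 is run on the unsubstituted enone 10 and the enolate is trapped with acetaldehyde to give the aldol adduct F2. Acid-catalysed dehydration (p-TsOH, benzene) gives the 2-ethylidene ketone F3. Deconjugative α-methylation of its extended enolate (KOtBu, MeI) places the methyl group anti to the C3 chain and turns the ethylidene into the vinyl group of 18.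

Step 13. Risk: slow oxidative addition and transmetalation at the tetrasubstituted triflate next to the quaternary carbon, with protodeboronation of 24 and hydrolysis of 23 back to 22. The fallback sets out from 9 and 22 and returns at 25. Hydroboration of 9 with 9-BBN and iodinolysis (iodine, NaOMe) gives the primary iodide F4. Halogen–lithium exchange (excess t-BuLi, −78 °C), transmetalation with CeCl3 and addition to ketone 22 give the tertiary alcohol F5. Acid-catalysed dehydration of the tertiary alcohol under equilibrating conditions (p-TsOH, benzene) should give the tetrasubstituted alkene 25.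

Further compounds
F1 | step 1 | allyl (3S)-3-[2-(1,3-dioxan-2-yl)ethyl]-2,4,4-trimethylcyclohex-1-en-1-yl carbonate | C=CCOC(=O)OC1=C(C)[C@@H](CCC2OCCCO2)C(C)(C)CC1
F2 | step 8 | 2-(1-hydroxyethyl)-4,4-dimethyl-3-(3-methylbut-3-en-1-yl)cyclohexan-1-one (C3 configured as in 18) | CC(O)C1C(=O)CCC(C)(C)[C@H]1CCC(C)=C
F3 | step 8 | 2-ethylidene-4,4-dimethyl-3-(3-methylbut-3-en-1-yl)cyclohexan-1-one (C3 configured as in 18) | CC=C1C(=O)CCC(C)(C)[C@H]1CCC(C)=C
F4 | step 13 | (1R,2R,4aS,8aS)-1-(2-iodoethyl)-5,5,8a-trimethyldecahydronaphthalen-2-ol | O[C@@H]1CC[C@H]2C(C)(C)CCC[C@]2(C)[C@H]1CCI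
F5 | step 13 | tertiary alcohol from addition of the F4-derived organocerium to 22 (diol; carbinol and C2 methyl centres unassigned) | O[C@@H]1CC[C@H]2C(C)(C)CCC[C@]2(C)[C@H]1CCC1(O)C(C)CC[C@@H]2C(C)(C)CCC[C@]12C
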